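**Retrosynthetic overview**
1. The last step removes all four MOM groups. Before that, ring C is made by contracting a seven-membered 2-aryl-1,3-benzodioxepin-5-one: C2 shifts from O3 to C3, which forms the C2–C3 bond and sets both ring stereocentres.
2. The seven-membered keto-acetal is assembled from a ring A 2,ω-dihydroxyacetophenone and the ring B aldehyde, which supplies C2.
3. Ring A is a protected resorcinol filled one position at a time: the C6 chain (directed lithiation/prenylation, hydration), O1 (C–H borylation/oxidation), then C8 and C4a through a bromide/iodide pair (Suzuki coupling, then Br/Li exchange and hydroxyacetylation).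
4. The (S)-lavandulyl unit is built from three small pieces by two boron 1,2-metallate shifts: a conjunctive coupling sets the stereocentre and a Matteson CH2 insertion follows.
5. Ring order: rings A and B are bought as benzene rings, the seven-membered acetal ring forms next, and it is contracted to ring C last.

Assumption: the hand of each chiral ligand (steps 1 and 11) is fixed in a first run by correlation (a sample of 7 oxidised to known (R)-lavandulol; CD of 29), since both ligand enantiomers are available.

"Lavandulyl" below means 5-methyl-2-(prop-1-en-2-yl)hex-4-en-1-yl.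

**Step 1**
Reactants: 1 isopropenylmagnesium bromide; 2 vinylboronic acid pinacol ester; 3 1-bromo-2-methylprop-1-ene
Product: 5 (R)-2-(2,6-dimethylhepta-1,5-dien-3-yl)-4,4,5,5-tetramethyl-1,3,2-dioxaborolane, via bromomagnesium isopropenyl(vinyl)borate 4 (not isolated)
Conditions: 2, THF, 0 °C, then 1 (1.0 equiv), rt, 30 min; NaOTf (2 equiv), Pd(OAc)2 (2 mol %), MandyPhos-type ligand (αR,αR)-2,2'-bis(α-dimethylaminobenzyl)-(S,S)-1,1'-bis[bis(4-methoxy-3,5-dimethylphenyl)phosphino]ferrocene (2.4 mol %), 3 (1.2 equiv), THF/DMSO, 40 °C, 16 h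
Reagents that add atoms: none
Why: Enantioselective conjunctive cross-coupling: the alkenylpalladium bromide (divalent palladium) binds the unsubstituted vinyl group of 4 and triggers a 1,2-metallate shift of the isopropenyl group from boron to the α-carbon, reductive elimination joins the β-carbon to the 2-methylpropenyl group, and the chiral diphosphine selects the alkene face and so sets the (R) stereocentre.

**Step 2**
Reactants: 5 (R)-allylic boronate
Product: 7 2-[(2R)-5-methyl-2-(prop-1-en-2-yl)hex-4-en-1-yl]-4,4,5,5-tetramethyl-1,3,2-dioxaborolane ((R)-lavandulyl-Bpin), via lithium chloromethylborate 6 (not isolated)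
Conditions: BrCH2Cl (2 equiv), nBuLi (1.8 equiv), Et2O, −78 °C → rt, 2 h
Reagents that add atoms: bromochloromethane ClCBr
Why: Matteson homologation: LiCH2Cl adds to boron and the secondary allylic carbon migrates 1,2 with retention while chloride leaves, so the stereocentre is carried over unchanged.

**Step 3**
Reactants: 8 1,3-bis(methoxymethoxy)benzene
Product: 9 1-bromo-2,4-bis(methoxymethoxy)benzene
Conditions: NBS (1.0 equiv), MeCN, 0 °C → rt
Reagents that add atoms: N-bromosuccinimide O=C1CCC(=O)N1Br
Why: Electrophilic aromatic bromination goes to C4 (para to one ether oxygen, ortho to the other) and avoids the crowded C2; no stereocentre is formed.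

**Step 4**
Reactants: 9 1-bromo-2,4-bis(methoxymethoxy)benzene
Product: 12 2,4-bis(methoxymethoxy)benzaldehyde, via aryllithium 10 (not isolated), via lithium hemiaminal alkoxide 11 (not isolated)
Conditions: nBuLi (1.05 equiv), THF, −78 °C; DMF, −78 °C → rt; H2O
Reagents that add atoms: N,N-dimethylformamide CN(C)C=O
Why: Bromine–lithium exchange followed by Bouveault-type formylation; exchange at −78 °C is faster than any directed lithiation, so the 2,4-pattern is kept.

**Step 5**
Reactants: 8 1,3-bis(methoxymethoxy)benzene; 13 1-bromo-3-methylbut-2-ene (prenyl bromide)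
Product: 15 1,3-bis(methoxymethoxy)-2-(3-methylbut-2-en-1-yl)benzene, via 2-lithioarene 14 (not isolated)
Conditions: nBuLi (1.1 equiv), THF, 0 °C → rt, 1 h; CuBr·SMe2 (10 mol %), 13, −78 °C → rt
Reagents that add atoms: none
Why: Directed ortho-metalation between the two cooperating MOM ethers, then copper-assisted SN2 allylation, places the future C6 chain.

**Step 6**
Reactants: 15 2-prenyl arene
Product: 16 4-[2,6-bis(methoxymethoxy)phenyl]-2-methylbutan-2-ol
Conditions: Co(acac)2 (10 mol %), PhSiH3 (2 equiv), O2 (1 atm), THF, rt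
Reagents that add atoms: dioxygen O=O
Why: Mukaiyama hydration (hydrogen-atom transfer to the only alkene present, then trapping of the tertiary radical by O2 and reduction) gives the Markovnikov tertiary alcohol under neutral conditions that spare the MOM ethers.

**Step 7**
Reactants: 16 tertiary alcohol
Product: 18 4-(3-hydroxy-3-methylbutyl)-3,5-bis(methoxymethoxy)phenol, via arylboronic pinacol ester 17 (not isolated)
Conditions: [Ir(OMe)(cod)]2 (1.5 mol %), dtbpy (3 mol %), B2pin2 (1.5 equiv), THF, 80 °C; then 30 % H2O2, aq NaOH, 0 °C (any O–Bpin on the alcohol is hydrolysed here)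
Reagents that add atoms: hydrogen peroxide OO; bis(pinacolato)diboron CC1(C)OB(OC1(C)C)B1OC(C)(C)C(C)(C)O1 (its boryl group stays only in 17)
Why: Sterically governed iridium-catalysed aromatic C–H borylation reacts at the only ring C–H with no ortho neighbour (para to the chain), and boronate oxidation gives the third ring oxygen as the only free phenol, which later becomes O1.

**Step 8**
Reactants: 18 phenol
Product: 20 2-bromo-6-iodo-4-(3-hydroxy-3-methylbutyl)-3,5-bis(methoxymethoxy)phenol, via monobromophenol 19 (not isolated)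
Conditions: NBS (1.0 equiv), CH2Cl2, −78 °C, 1 h; then NIS (1.05 equiv), −78 → 0 °C
Reagents that add atoms: N-bromosuccinimide O=C1CCC(=O)N1Br; N-iodosuccinimide O=C1CCC(=O)N1I
Why: Sequential electrophilic aromatic halogenation: the two free positions are equivalent and strongly activated, so one equivalent of NBS in the cold gives the monobromide and NIS fills the last position, leaving two handles of different reactivity before any alkene is present.

**Step 9**
Reactants: 20 bromo-iodophenol; 7 (R)-lavandulyl-Bpin
Product: 21 2-bromo-4-(3-hydroxy-3-methylbutyl)-3,5-bis(methoxymethoxy)-6-[(2S)-lavandulyl]phenol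
Conditions: Pd2(dba)3 (2.5 mol %), RuPhos (10 mol %), NaOtBu (4 equiv), toluene/H2O 10:1, 60 °C, 7 as limiting reagent (0.95 equiv)
Reagents that add atoms: none
Why: B-alkyl Suzuki–Miyaura coupling: zerovalent palladium inserts into the carbon–iodine bond much faster than into the carbon–bromine bond, and the stereocentre sits β to boron and is not involved (the descriptor changes from R to S only because the substituent ranking changes).

**Step 10**
Reactants: 21 bromophenol; 22 2,2-dimethyl-1,3-dioxolan-4-one (glycolic acid acetonide)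
Product: 25 2-hydroxy-1-{2-hydroxy-5-(3-hydroxy-3-methylbutyl)-4,6-bis(methoxymethoxy)-3-[(2S)-lavandulyl]phenyl}ethan-1-one, via trilithio species 23 (not isolated), via lithium hemiketal alkoxide 24 (not isolated)
Conditions: nBuLi (3.1 equiv), THF, −78 °C; 22 (1.5 equiv), −78 → −20 °C; H2O
Reagents that add atoms: none
Why: After deprotonation of both OH groups, bromine–lithium exchange and acylation by the lactone give a hemiketal alkoxide that is stable in the cold (so no over-addition) and loses acetone on quench to release the free hydroxyacetyl group; the lavandulyl stereocentre is not touched.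

**Step 11**
Reactants: 25 ring A 2,ω-dihydroxyacetophenone; 12 2,4-bis(methoxymethoxy)benzaldehyde
Product: 28 (2R,3R)-2-[2,4-bis(methoxymethoxy)phenyl]-3-hydroxy-6-(3-hydroxy-3-methylbutyl)-5,7-bis(methoxymethoxy)-8-[(2S)-lavandulyl]chroman-4-one, via dimethyl acetal 26 (not isolated), via seven-membered keto-acetal 27 (not isolated)
Conditions: (i) HC(OMe)3 (1.5 equiv), PPTS (5 mol %), 4 Å MS, CH2Cl2, rt, then evaporate volatiles; (ii) Sc(OTf)3 (10 mol %), chiral N,N'-dioxide ligand [pipecolic-acid-derived, propane-1,3-diyl-bridged bis(N-oxide) bis(2,6-diisopropylanilide)] (11 mol %, enantiomer chosen for the 2R,3R configuration of 28), iPr2NEt (20 mol %), 4 Å MS, CH2Cl2, −20 °C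
Reagents that add atoms: trimethyl orthoformate COC(OC)OC (its methoxy groups stay only in 26)
Why: Proposed new method: catalytic enantioselective ring contraction by a 1,2-shift of C2 from O3 to C3 – transacetalisation first ties 25 and the aldehyde carbon into the seven-membered keto-acetal 27 (racemic at C2, which does not matter), the chiral scandium complex (trivalent scandium) then chelates the ketone oxygen and O3, the amine removes the acidified C3–H to give a scandium enediolate while the C2–O3 bond ionises to an aryloxycarbenium ion stabilised by the 2,4-dialkoxyphenyl ring, and the tethered ion pair recloses from C3 to C2 (6-(enolendo)-endo-trig, chair with aryl and O3 equatorial, hence 2,3-trans; the ligand blocks one enediolate face, hence 3R and with it 2R), a stepwise ionic and stereoconvergent process driven by exchange of an acetal C–O bond for a C–C bond and by the change from a seven- to a six-membered ring; the closest known reaction types are the acetal [1,2]-Wittig rearrangement, the Petasis–Ferrier rearrangement and chiral-Lewis-acid-catalysed [1,3] O-to-C rearrangements of benzylic enol ethers.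

**Step 12**
Reactants: 28 tetra-MOM flavanonol
Product: 29 (2R,3R)-2-(2,4-dihydroxyphenyl)-3,5,7-trihydroxy-6-(3-hydroxy-3-methylbutyl)-8-[(2S)-lavandulyl]chroman-4-one (target)
Conditions: HCl (1.25 M in MeOH), 0 °C → rt
Reagents that add atoms: none
Why: Acid-catalysed acetal exchange (methanolysis) cleaves the four aryl MOM ethers under dilute, cold conditions that leave the non-activated tertiary alcohol and both alkenes alone; C3 does not epimerise in acid, and any reversible opening at C2 returns the more stable 2,3-trans isomer.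

**Compound list**
1 | isopropenylmagnesium bromide | C=C(C)[Mg]Br | starting material
2 | vinylboronic acid pinacol ester | C=CB1OC(C)(C)C(C)(C)O1 | starting material
3 | 1-bromo-2-methylprop-1-ene | CC(C)=CBr | starting material
4 | bromomagnesium isopropenyl(vinyl)(pinacolato)borate | C=C[B-]1(C(C)=C)OC(C)(C)C(C)(C)O1.[Mg+2].[Br-] | intermediate
5 | (R)-2-(2,6-dimethylhepta-1,5-dien-3-yl)-4,4,5,5-tetramethyl-1,3,2-dioxaborolane | C=C(C)[C@@H](CC=C(C)C)B1OC(C)(C)C(C)(C)O1 | intermediate
6 | lithium chloromethyl[(R)-2,6-dimethylhepta-1,5-dien-3-yl](pinacolato)borate | C=C(C)[C@@H](CC=C(C)C)[B-]1(CCl)OC(C)(C)C(C)(C)O1.[Li+] | intermediate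
7 | (R)-lavandulylboronic acid pinacol ester | C=C(C)[C@@H](CC=C(C)C)CB1OC(C)(C)C(C)(C)O1 | intermediate
8 | 1,3-bis(methoxymethoxy)benzene | COCOc1cccc(OCOC)c1 | starting material
9 | 1-bromo-2,4-bis(methoxymethoxy)benzene | COCOc1ccc(Br)c(OCOC)c1 | intermediate
10 | 2,4-bis(methoxymethoxy)phenyllithium | COCOc1ccc([Li])c(OCOC)c1 | intermediate
11 | lithium [2,4-bis(methoxymethoxy)phenyl](dimethylamino)methoxide | COCOc1ccc(C(O[Li])N(C)C)c(OCOC)c1 | intermediate
12 | 2,4-bis(methoxymethoxy)benzaldehyde | COCOc1ccc(C=O)c(OCOC)c1 | intermediate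
13 | 1-bromo-3-methylbut-2-ene | CC(C)=CCBr | starting material
14 | 2,6-bis(methoxymethoxy)phenyllithium | COCOc1cccc(OCOC)c1[Li] | intermediate
15 | 1,3-bis(methoxymethoxy)-2-(3-methylbut-2-en-1-yl)benzene | COCOc1cccc(OCOC)c1CC=C(C)C | intermediate
16 | 4-[2,6-bis(methoxymethoxy)phenyl]-2-methylbutan-2-ol | COCOc1cccc(OCOC)c1CCC(C)(C)O | intermediate
17 | 4-[2,6-bis(methoxymethoxy)-4-(4,4,5,5-tetramethyl-1,3,2-dioxaborolan-2-yl)phenyl]-2-methylbutan-2-ol | COCOc1cc(B2OC(C)(C)C(C)(C)O2)cc(OCOC)c1CCC(C)(C)O | intermediate
18 | 4-(3-hydroxy-3-methylbutyl)-3,5-bis(methoxymethoxy)phenol | COCOc1cc(O)cc(OCOC)c1CCC(C)(C)O | intermediate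
19 | 2-bromo-4-(3-hydroxy-3-methylbutyl)-3,5-bis(methoxymethoxy)phenol | Oc1cc(OCOC)c(CCC(C)(C)O)c(OCOC)c1Br | intermediate
20 | 2-bromo-6-iodo-4-(3-hydroxy-3-methylbutyl)-3,5-bis(methoxymethoxy)phenol | Oc1c(I)c(OCOC)c(CCC(C)(C)O)c(OCOC)c1Br | intermediate
21 | 2-bromo-4-(3-hydroxy-3-methylbutyl)-3,5-bis(methoxymethoxy)-6-[(2S)-lavandulyl]phenol | C=C(C)[C@@H](CC=C(C)C)Cc1c(O)c(Br)c(OCOC)c(CCC(C)(C)O)c1OCOC | intermediate
22 | 2,2-dimethyl-1,3-dioxolan-4-one | CC1(C)OCC(=O)O1 | starting material
23 | trilithio species of 21 (aryl C–Li in place of C–Br, lithium phenoxide, lithium tert-alkoxide) | C=C(C)[C@@H](CC=C(C)C)Cc1c(O[Li])c([Li])c(OCOC)c(CCC(C)(C)O[Li])c1OCOC | intermediate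
24 | lithium hemiketal alkoxide (aryl added to C4 of the dioxolanone, epimers at the new carbon) | C=C(C)[C@@H](CC=C(C)C)Cc1c(O[Li])c(C2(O[Li])COC(C)(C)O2)c(OCOC)c(CCC(C)(C)O[Li])c1OCOC | intermediate
25 | 2-hydroxy-1-{2-hydroxy-5-(3-hydroxy-3-methylbutyl)-4,6-bis(methoxymethoxy)-3-[(2S)-lavandulyl]phenyl}ethan-1-one | C=C(C)[C@@H](CC=C(C)C)Cc1c(O)c(C(=O)CO)c(OCOC)c(CCC(C)(C)O)c1OCOC | intermediate
26 | 1-(dimethoxymethyl)-2,4-bis(methoxymethoxy)benzene | COCOc1ccc(C(OC)OC)c(OCOC)c1 | intermediate
27 | 2-[2,4-bis(methoxymethoxy)phenyl]-7-(3-hydroxy-3-methylbutyl)-6,8-bis(methoxymethoxy)-9-[(2S)-lavandulyl]-4H-1,3-benzodioxepin-5-one (both epimers at C2) | C=C(C)[C@@H](CC=C(C)C)Cc1c(OCOC)c(CCC(C)(C)O)c(OCOC)c2c1OC(c1ccc(OCOC)cc1OCOC)OCC2=O | intermediate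
28 | (2R,3R)-2-[2,4-bis(methoxymethoxy)phenyl]-3-hydroxy-6-(3-hydroxy-3-methylbutyl)-5,7-bis(methoxymethoxy)-8-[(2S)-lavandulyl]chroman-4-one | C=C(C)[C@@H](CC=C(C)C)Cc1c(OCOC)c(CCC(C)(C)O)c(OCOC)c2c1O[C@H](c1ccc(OCOC)cc1OCOC)[C@@H](O)C2=O | intermediate
29 | (2R,3R)-2-(2,4-dihydroxyphenyl)-3,5,7-trihydroxy-6-(3-hydroxy-3-methylbutyl)-8-[(2S)-lavandulyl]chroman-4-one | C=C(C)[C@@H](CC=C(C)C)Cc1c(O)c(CCC(C)(C)O)c(O)c2c1O[C@H](c1ccc(O)cc1O)[C@@H](O)C2=O | target

**Step count**
- Total steps: 12.
- Longest linear sequence: 8 steps (8 → 29, steps 5–12).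

**The three steps most likely to fail**

**Step 11 (the new step).** It may stall at 27, hydrolyse back to 25 and 12, or give low enantioselectivity. A wrong ring C hand would show up as a diastereomer because of the lavandulyl centre, so it can be separated. The fallback uses known chemistry, sets out from 25 (together with 12) and comes back at 28. A direct syn-selective aldol addition of the α-hydroxy ketone 25 to 12 is run under the dinuclear zinc catalyst made from ZnEt2 and ProPhenol (extra ZnEt2 for the free OH groups, 4 Å MS, THF, −20 °C). This gives the (2R,3S)-syn-diol F1. An intramolecular Mitsunobu etherification (PPh3, DIAD, THF, 0 °C) then lets the phenol oxygen displace the benzylic hydroxyl with inversion, which closes ring C as the 2,3-trans isomer 28.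

**Step 9.** Three things can go wrong:
- The β-branched alkyl pinacol boronate may transmetallate slowly.
- β-Hydride elimination could erode the stereocentre.
- The carbon–bromine bond may start to react.

The fallback sets out from 7 and comes back at 21. Oxidation of 7 (NaBO3·4H2O, THF/H2O) gives (R)-lavandulol F2. An Appel reaction (I2, PPh3, imidazole) gives (R)-lavandulyl iodide F3. Zinc insertion (Zn dust, LiCl, THF) gives (R)-lavandulylzinc iodide F4. A Negishi coupling with 20 at room temperature (Pd(OAc)2, SPhos, THF, slow addition of the zinc reagent to tolerate the OH groups) reacts only at the aryl iodide and gives 21.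

**Step 12.** Protic acid may close the tertiary alcohol or the alkenes onto the neighbouring phenols to form chromans. The fallback sets out from 28 and comes back at 29. TMSOTf with 2,2'-bipyridyl (MeCN, 0 °C → rt) converts the aryl MOM ethers, through methoxymethyl-bipyridinium salts and without free acid, into silyl ethers and also silylates both alcohols. This gives the hexakis(trimethylsilyl) ether F5. Near-neutral desilylation (KF, MeOH/pH 7 buffer, rt) then gives 29.

**Further compounds**
F1 | step 11 | (2R,3S)-3-[2,4-bis(methoxymethoxy)phenyl]-2,3-dihydroxy-1-{2-hydroxy-5-(3-hydroxy-3-methylbutyl)-4,6-bis(methoxymethoxy)-3-[(2S)-lavandulyl]phenyl}propan-1-one | C=C(C)[C@@H](CC=C(C)C)Cc1c(O)c(C(=O)[C@H](O)[C@@H](O)c2ccc(OCOC)cc2OCOC)c(OCOC)c(CCC(C)(C)O)c1OCOC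
F2 | step 9 | (R)-lavandulol | C=C(C)[C@@H](CC=C(C)C)CO
F3 | step 9 | (R)-lavandulyl iodide | C=C(C)[C@@H](CC=C(C)C)CI
F4 | step 9 | (R)-lavandulylzinc iodide | C=C(C)[C@@H](CC=C(C)C)C[Zn]I
F5 | step 12 | hexakis(trimethylsilyl) ether of 29 | C=C(C)[C@@H](CC=C(C)C)Cc1c(O[Si](C)(C)C)c(CCC(C)(C)O[Si](C)(C)C)c(O[Si](C)(C)C)c2c1O[C@H](c1ccc(O[Si](C)(C)C)cc1O[Si](C)(C)C)[C@@H](O[Si](C)(C)C)C2=O
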